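**Retrosynthetic overview**
- The target is reached by one global hydrogenation (C=C, benzyl ether, diphenylmethylene ketal) of an 18-membered macrocyclic stilbene. That ring is closed last, by an intramolecular Wittig reaction that forms the bridge between rings B and C.
- The (S)-carbinol comes from asymmetric transfer hydrogenation of an open-chain aryl benzyl ketone, before ring closure.
- Key C–C bond (carbonyl carbon to benzylic CH2): intermolecular decarboxylative Claisen condensation of the enediolate of a ring C–D arylacetic acid with a ring A–B methyl benzoate.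
- Both diaryl ethers are made by SNAr: gallate phenol with 4-fluorobenzaldehyde (A–O–B), and 3-hydroxyphenylacetic acid with 3-benzyloxy-2-fluorobenzaldehyde (C–O–D).
- Ring order: the four benzene rings are bought; the protecting dioxole ring on ring A is formed first and the macrocycle last.

Assumption: ring A is the trioxygenated ring at the carbinol, ring B the para-phenylene, ring C the 1,2,3-trisubstituted ring, ring D the meta-phenylene; TBS is tert-butyldimethylsilyl; the stilbene from ring closure is carried on as an E/Z mixture because both isomers give the same hydrogenation product.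

**Route**

Step 1
Reactants: 1 methyl gallate
Product: 2 methyl 7-hydroxy-2,2-diphenyl-1,3-benzodioxole-5-carboxylate
Conditions: Ph2CCl2 (1.3 equiv), neat, 180 °C, 20 min
Reagents that add atoms: dichlorodiphenylmethane ClC(Cl)(c1ccccc1)c1ccccc1
Why: Ketalisation of a catechol with a gem-dichloride, in which two adjacent phenols of the symmetric triol close the five-membered diphenylmethylene ketal and exactly one phenol stays free.

Step 2
Reactants: 2 methyl 7-hydroxy-2,2-diphenyl-1,3-benzodioxole-5-carboxylate, 3 4-fluorobenzaldehyde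
Product: 4 methyl 7-(4-formylphenoxy)-2,2-diphenyl-1,3-benzodioxole-5-carboxylate
Conditions: K2CO3, DMF, 110 °C
Reagents that add atoms: none
Why: Nucleophilic aromatic substitution (SNAr) of the para-formyl-activated fluoride by the phenoxide gives the A–O–B diaryl ether, and the ester and ketal are inert to dry carbonate.

Step 3
Reactants: 4 methyl 7-(4-formylphenoxy)-2,2-diphenyl-1,3-benzodioxole-5-carboxylate
Product: 5 methyl 7-[4-(1,3-dioxolan-2-yl)phenoxy]-2,2-diphenyl-1,3-benzodioxole-5-carboxylate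
Conditions: HOCH2CH2OH (5 equiv), PPTS (cat.), toluene, reflux, Dean–Stark
Reagents that add atoms: ethylene glycol OCCO
Why: Acid-catalysed acetalisation with azeotropic water removal masks the aldehyde against the later enolate and hydride steps, and the mild pyridinium acid leaves the methyl ester and the catechol ketal alone.

Step 4
Reactants: 6 2-fluoro-3-hydroxybenzaldehyde
Product: 7 3-(benzyloxy)-2-fluorobenzaldehyde
Conditions: BnBr, K2CO3, DMF, rt
Reagents that add atoms: benzyl bromide BrCc1ccccc1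
Why: Williamson ether synthesis on the phenoxide installs a benzyl ether that is removed only in the final hydrogenation.

Step 5
Reactants: 7 3-(benzyloxy)-2-fluorobenzaldehyde, 8 (3-hydroxyphenyl)acetic acid
Product: 9 {3-[2-(benzyloxy)-6-formylphenoxy]phenyl}acetic acid
Conditions: K2CO3 (3 equiv), DMSO, 120 °C; then 1 M HCl to pH 3
Reagents that add atoms: none
Why: SNAr of the ortho-formyl-activated fluoride by the phenoxide gives the C–O–D diaryl ether, and the acid is carried as its carboxylate so that its CH2 cannot condense with the aldehyde.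

Step 6
Reactants: 9 {3-[2-(benzyloxy)-6-formylphenoxy]phenyl}acetic acid
Product: 10 {3-[2-(benzyloxy)-6-(hydroxymethyl)phenoxy]phenyl}acetic acid
Conditions: NaBH4, THF/MeOH, 0 °C to rt; then 1 M HCl to pH 3
Reagents that add atoms: none
Why: Chemoselective borohydride reduction converts the aldehyde into the benzylic alcohol while the carboxylate is not reduced.

Step 7
Reactants: 10 {3-[2-(benzyloxy)-6-(hydroxymethyl)phenoxy]phenyl}acetic acid
Product: 12 {3-[2-(benzyloxy)-6-({[tert-butyl(dimethyl)silyl]oxy}methyl)phenoxy]phenyl}acetic acid, via bis-silylated ester 11 (not isolated)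
Conditions: TBSCl (2.4 equiv), imidazole, DMF, rt; then K2CO3, MeOH/THF/H2O, rt; AcOH to pH 5
Reagents that add atoms: tert-butyldimethylsilyl chloride CC(C)(C)[Si](C)(C)Cl
Why: Silylation of both the alcohol and the acid followed by selective hydrolysis of the far more labile silyl ester leaves the primary TBS ether and frees the acid.

Step 8
Reactants: 12 {3-[2-(benzyloxy)-6-({[tert-butyl(dimethyl)silyl]oxy}methyl)phenoxy]phenyl}acetic acid, 5 methyl 7-[4-(1,3-dioxolan-2-yl)phenoxy]-2,2-diphenyl-1,3-benzodioxole-5-carboxylate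
Product: 15 2-{3-[2-(benzyloxy)-6-({[tert-butyl(dimethyl)silyl]oxy}methyl)phenoxy]phenyl}-1-{7-[4-(1,3-dioxolan-2-yl)phenoxy]-2,2-diphenyl-1,3-benzodioxol-5-yl}ethan-1-one, via dilithium enediolate 13 (not isolated), via beta-keto acid 14 (not isolated)
Conditions: 12 (1.2 equiv), LiN(SiMe3)2 (3.6 equiv), THF, −78 to 0 °C; 5 (1.0 equiv), −20 °C to rt; then AcOH, 0 °C; extract, toluene, 50 °C
Reagents that add atoms: none
Why: Intermolecular crossed Claisen condensation of the arylacetic acid enediolate with the non-enolisable methyl benzoate (the carboxylate cannot self-condense), driven by deprotonation of the beta-keto carboxylate and finished by decarboxylation of the beta-keto acid on mild acidification, joins the A–B and C–D fragments.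

Step 9
Reactants: 15 the ketone from step 8
Product: 16 (1S)-2-{3-[2-(benzyloxy)-6-({[tert-butyl(dimethyl)silyl]oxy}methyl)phenoxy]phenyl}-1-{7-[4-(1,3-dioxolan-2-yl)phenoxy]-2,2-diphenyl-1,3-benzodioxol-5-yl}ethan-1-ol
Conditions: RuCl[(S,S)-TsDPEN](p-cymene) (2 mol %), HCO2H/Et3N (5:2), DMF, 35 °C
Reagents that add atoms: none
Why: Noyori asymmetric transfer hydrogenation of an aryl benzyl ketone without ortho substituents, in which the (S,S) catalyst delivers hydride to the Re face of the carbonyl (the same sense as acetophenone to (S)-1-phenylethanol) and sets the S carbinol; acetal, silyl ether and benzyl ether are untouched.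

Step 10
Reactants: 16 the (S)-alcohol from step 9
Product: 17 (1S)-2-{3-[2-(benzyloxy)-6-({[tert-butyl(dimethyl)silyl]oxy}methyl)phenoxy]phenyl}-1-{7-[4-(1,3-dioxolan-2-yl)phenoxy]-2,2-diphenyl-1,3-benzodioxol-5-yl}ethyl acetate
Conditions: Ac2O, pyridine, DMAP (cat.), CH2Cl2, rt
Reagents that add atoms: acetic anhydride CC(=O)OC(C)=O
Why: DMAP-catalysed O-acylation with retention at carbon protects the secondary benzylic alcohol so that only the primary position is converted into the bromide later.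

Step 11
Reactants: 17 the (S)-acetate TBS ether
Product: 18 (1S)-2-{3-[2-(benzyloxy)-6-(hydroxymethyl)phenoxy]phenyl}-1-{7-[4-(1,3-dioxolan-2-yl)phenoxy]-2,2-diphenyl-1,3-benzodioxol-5-yl}ethyl acetate
Conditions: HF·pyridine, pyridine, THF, 0 °C to rt
Reagents that add atoms: none
Why: Fluoride-mediated desilylation under pyridine buffering removes the primary TBS ether without touching the acetate, the dioxolane or the catechol ketal.

Step 12
Reactants: 18 the primary benzylic alcohol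
Product: 19 (1S)-2-{3-[2-(benzyloxy)-6-(bromomethyl)phenoxy]phenyl}-1-{7-[4-(1,3-dioxolan-2-yl)phenoxy]-2,2-diphenyl-1,3-benzodioxol-5-yl}ethyl acetate
Conditions: CBr4, PPh3, CH2Cl2, 0 °C
Reagents that add atoms: carbon tetrabromide BrC(Br)(Br)Br
Why: The Appel reaction converts the primary benzylic alcohol into the bromide under neutral conditions that spare the acetal and the secondary acetate.

Step 13
Reactants: 19 the benzylic bromide
Product: 20 [2-(3-{(2S)-2-acetoxy-2-{7-[4-(1,3-dioxolan-2-yl)phenoxy]-2,2-diphenyl-1,3-benzodioxol-5-yl}ethyl}phenoxy)-3-(benzyloxy)benzyl]triphenylphosphonium bromide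
Conditions: PPh3, toluene, 90 °C
Reagents that add atoms: triphenylphosphine c1ccc(cc1)P(c1ccccc1)c1ccccc1
Why: SN2 quaternisation of triphenylphosphine by the primary benzylic bromide gives the Wittig salt, which precipitates from toluene.

Step 14
Reactants: 20 the phosphonium bromide acetal
Product: 21 [2-(3-{(2S)-2-acetoxy-2-[7-(4-formylphenoxy)-2,2-diphenyl-1,3-benzodioxol-5-yl]ethyl}phenoxy)-3-(benzyloxy)benzyl]triphenylphosphonium bromide
Conditions: 1 M aq. HBr, THF, rt
Reagents that add atoms: water O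
Why: Acid-catalysed acetal hydrolysis frees the ring B aldehyde under dilute acid that the acetate, the benzyl ether and the diphenylmethylene ketal survive, with bromide kept as the counter-ion.

Step 15
Reactants: 21 the phosphonium bromide aldehyde
Product: 24 (S)-configured macrocyclic stilbene alcohol (E/Z mixture; ring A diphenylmethylene ketal; ring C benzyl ether), via phosphonium ylide 22 (not isolated), via macrocyclic stilbene acetate 23 (not isolated)
Conditions: NaOMe (excess), MeOH/CH2Cl2, rt, 21 added over 20 h (final 1 mM); then 6 h, rt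
Reagents that add atoms: none
Why: Intramolecular Wittig olefination under high dilution closes the 18-membered ring at the B–C bridge and the same methoxide cleaves the acetate by transesterification, while the carbinol C–H is not acidic so the stereocentre is untouched.

Step 16
Reactants: 24 the macrocyclic stilbene alcohol
Product: 25 target CNP0333307.1, the (S)-configured 18-membered bis(bibenzyl) triphenol carbinol
Conditions: H2 (1 atm), 10% Pd/C, THF/EtOAc, rt, monitored
Reagents that add atoms: none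
Why: Catalytic hydrogenation saturates both stilbene isomers and hydrogenolyses the benzyl ether and the diphenylmethylene ketal in one operation, and in neutral, acid-free solvent the secondary benzylic C–OH is retained so the S centre is kept.

**Compound list**
1 | methyl gallate (methyl 3,4,5-trihydroxybenzoate) | COC(=O)c1cc(O)c(O)c(O)c1 | starting material
2 | methyl 7-hydroxy-2,2-diphenyl-1,3-benzodioxole-5-carboxylate | COC(=O)c1cc(O)c2OC(c3ccccc3)(c3ccccc3)Oc2c1 | intermediate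
3 | 4-fluorobenzaldehyde | O=Cc1ccc(F)cc1 | starting material
4 | methyl 7-(4-formylphenoxy)-2,2-diphenyl-1,3-benzodioxole-5-carboxylate | COC(=O)c1cc(Oc2ccc(C=O)cc2)c2OC(c3ccccc3)(c3ccccc3)Oc2c1 | intermediate
5 | methyl 7-[4-(1,3-dioxolan-2-yl)phenoxy]-2,2-diphenyl-1,3-benzodioxole-5-carboxylate (fragment A–B) | COC(=O)c1cc(Oc2ccc(cc2)C2OCCO2)c2OC(c3ccccc3)(c3ccccc3)Oc2c1 | intermediate
6 | 2-fluoro-3-hydroxybenzaldehyde | O=Cc1cccc(O)c1F | starting material
7 | 3-(benzyloxy)-2-fluorobenzaldehyde | O=Cc1cccc(OCc2ccccc2)c1F | intermediate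
8 | (3-hydroxyphenyl)acetic acid | OC(=O)Cc1cccc(O)c1 | starting material
9 | {3-[2-(benzyloxy)-6-formylphenoxy]phenyl}acetic acid | OC(=O)Cc1cccc(Oc2c(C=O)cccc2OCc2ccccc2)c1 | intermediate
10 | {3-[2-(benzyloxy)-6-(hydroxymethyl)phenoxy]phenyl}acetic acid | OC(=O)Cc1cccc(Oc2c(CO)cccc2OCc2ccccc2)c1 | intermediate
11 | tert-butyldimethylsilyl {3-[2-(benzyloxy)-6-({[tert-butyl(dimethyl)silyl]oxy}methyl)phenoxy]phenyl}acetate (not isolated) | CC(C)(C)[Si](C)(C)OCc1cccc(OCc2ccccc2)c1Oc1cccc(CC(=O)O[Si](C)(C)C(C)(C)C)c1 | intermediate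
12 | {3-[2-(benzyloxy)-6-({[tert-butyl(dimethyl)silyl]oxy}methyl)phenoxy]phenyl}acetic acid (fragment C–D) | CC(C)(C)[Si](C)(C)OCc1cccc(OCc2ccccc2)c1Oc1cccc(CC(O)=O)c1 | intermediate
13 | dilithium enediolate of 12, dilithium 2-aryl-ethene-1,1-diolate (not isolated) | [Li+].[Li+].CC(C)(C)[Si](C)(C)OCc1cccc(OCc2ccccc2)c1Oc1cccc(c1)C=C([O-])[O-] | intermediate
14 | racemic 2-{3-[2-(benzyloxy)-6-({[tert-butyl(dimethyl)silyl]oxy}methyl)phenoxy]phenyl}-3-{7-[4-(1,3-dioxolan-2-yl)phenoxy]-2,2-diphenyl-1,3-benzodioxol-5-yl}-3-oxopropanoic acid (not isolated) | CC(C)(C)[Si](C)(C)OCc1cccc(OCc2ccccc2)c1Oc1cccc(c1)C(C(O)=O)C(=O)c1cc(Oc2ccc(cc2)C2OCCO2)c2OC(c3ccccc3)(c3ccccc3)Oc2c1 | intermediate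
15 | 2-{3-[2-(benzyloxy)-6-({[tert-butyl(dimethyl)silyl]oxy}methyl)phenoxy]phenyl}-1-{7-[4-(1,3-dioxolan-2-yl)phenoxy]-2,2-diphenyl-1,3-benzodioxol-5-yl}ethan-1-one | CC(C)(C)[Si](C)(C)OCc1cccc(OCc2ccccc2)c1Oc1cccc(c1)CC(=O)c1cc(Oc2ccc(cc2)C2OCCO2)c2OC(c3ccccc3)(c3ccccc3)Oc2c1 | intermediate
16 | (1S)-2-{3-[2-(benzyloxy)-6-({[tert-butyl(dimethyl)silyl]oxy}methyl)phenoxy]phenyl}-1-{7-[4-(1,3-dioxolan-2-yl)phenoxy]-2,2-diphenyl-1,3-benzodioxol-5-yl}ethan-1-ol | CC(C)(C)[Si](C)(C)OCc1cccc(OCc2ccccc2)c1Oc1cccc(c1)C[C@H](O)c1cc(Oc2ccc(cc2)C2OCCO2)c2OC(c3ccccc3)(c3ccccc3)Oc2c1 | intermediate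
17 | (1S)-2-{3-[2-(benzyloxy)-6-({[tert-butyl(dimethyl)silyl]oxy}methyl)phenoxy]phenyl}-1-{7-[4-(1,3-dioxolan-2-yl)phenoxy]-2,2-diphenyl-1,3-benzodioxol-5-yl}ethyl acetate | CC(C)(C)[Si](C)(C)OCc1cccc(OCc2ccccc2)c1Oc1cccc(c1)C[C@H](OC(C)=O)c1cc(Oc2ccc(cc2)C2OCCO2)c2OC(c3ccccc3)(c3ccccc3)Oc2c1 | intermediate
18 | (1S)-2-{3-[2-(benzyloxy)-6-(hydroxymethyl)phenoxy]phenyl}-1-{7-[4-(1,3-dioxolan-2-yl)phenoxy]-2,2-diphenyl-1,3-benzodioxol-5-yl}ethyl acetate | OCc1cccc(OCc2ccccc2)c1Oc1cccc(c1)C[C@H](OC(C)=O)c1cc(Oc2ccc(cc2)C2OCCO2)c2OC(c3ccccc3)(c3ccccc3)Oc2c1 | intermediate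
19 | (1S)-2-{3-[2-(benzyloxy)-6-(bromomethyl)phenoxy]phenyl}-1-{7-[4-(1,3-dioxolan-2-yl)phenoxy]-2,2-diphenyl-1,3-benzodioxol-5-yl}ethyl acetate | BrCc1cccc(OCc2ccccc2)c1Oc1cccc(c1)C[C@H](OC(C)=O)c1cc(Oc2ccc(cc2)C2OCCO2)c2OC(c3ccccc3)(c3ccccc3)Oc2c1 | intermediate
20 | [2-(3-{(2S)-2-acetoxy-2-{7-[4-(1,3-dioxolan-2-yl)phenoxy]-2,2-diphenyl-1,3-benzodioxol-5-yl}ethyl}phenoxy)-3-(benzyloxy)benzyl]triphenylphosphonium bromide | [Br-].c1ccc(cc1)[P+](c1ccccc1)(c1ccccc1)Cc1cccc(OCc2ccccc2)c1Oc1cccc(c1)C[C@H](OC(C)=O)c1cc(Oc2ccc(cc2)C2OCCO2)c2OC(c3ccccc3)(c3ccccc3)Oc2c1 | intermediate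
21 | [2-(3-{(2S)-2-acetoxy-2-[7-(4-formylphenoxy)-2,2-diphenyl-1,3-benzodioxol-5-yl]ethyl}phenoxy)-3-(benzyloxy)benzyl]triphenylphosphonium bromide | [Br-].c1ccc(cc1)[P+](c1ccccc1)(c1ccccc1)Cc1cccc(OCc2ccccc2)c1Oc1cccc(c1)C[C@H](OC(C)=O)c1cc(Oc2ccc(C=O)cc2)c2OC(c3ccccc3)(c3ccccc3)Oc2c1 | intermediate
22 | benzylidene-triphenylphosphorane (ylide) formed from 21 by loss of HBr, S acetate (not isolated) | c1ccc(cc1)P(c1ccccc1)(c1ccccc1)=Cc1cccc(OCc2ccccc2)c1Oc1cccc(c1)C[C@H](OC(C)=O)c1cc(Oc2ccc(C=O)cc2)c2OC(c3ccccc3)(c3ccccc3)Oc2c1 | intermediate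
23 | macrocyclic stilbene acetate, E/Z mixture (not isolated): 18-membered ring ring A C1–CH(OAc)–CH2–ring D C1, ring D C3–O–ring C C2, ring C C1–CH=CH–ring B C1, ring B C4–O–ring A C5; ring A C3/C4 carry the O–CPh2–O ketal, ring C C3 carries OBn; S at the acetoxy carbon | C1=Cc2cccc(OCc3ccccc3)c2Oc2cccc(c2)C[C@H](OC(C)=O)c2cc(Oc3ccc1cc3)c3OC(c4ccccc4)(c4ccccc4)Oc3c2 | intermediate
24 | macrocyclic stilbene alcohol, E/Z mixture: same ring as 23 with free OH at the S carbinol carbon | C1=Cc2cccc(OCc3ccccc3)c2Oc2cccc(c2)C[C@H](O)c2cc(Oc3ccc1cc3)c3OC(c4ccccc4)(c4ccccc4)Oc3c2 | intermediate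
25 | CNP0333307.1: 18-membered ring ring A C1–(S)-CH(OH)–CH2–ring D C1, ring D C3–O–ring C C2, ring C C1–CH2CH2–ring B C1, ring B C4–O–ring A C5; OH on ring A C3 and C4 and on ring C C3 | Oc1cc2cc(c1O)Oc1ccc(cc1)CCc1cccc(O)c1Oc1cccc(c1)C[C@@H]2O | target

**Step count**
Total steps: 16. Longest linear sequence: 13 steps (steps 4 to 16, starting from 6); the ring A–B branch (steps 1 to 3) joins at step 8.

**Steps most likely to fail and fallbacks**

Step 8 (Claisen condensation onto an electron-rich benzoate may be sluggish). The fallback sets out from 5 and comes back at 14, which loses CO2 to 15 as in the route. Ester 5 is reduced with iBu2AlH (CH2Cl2, −78 °C) to {7-[4-(1,3-dioxolan-2-yl)phenoxy]-2,2-diphenyl-1,3-benzodioxol-5-yl}methanol F1. F1 is oxidised with MnO2 (CH2Cl2, rt) to 7-[4-(1,3-dioxolan-2-yl)phenoxy]-2,2-diphenyl-1,3-benzodioxole-5-carbaldehyde F2. Enediolate 13 (from 12 and LiN(SiMe3)2, THF, −78 °C) then adds to the much more electrophilic aldehyde in an intermolecular aldol (Ivanov) reaction. This gives 2-{3-[2-(benzyloxy)-6-({[tert-butyl(dimethyl)silyl]oxy}methyl)phenoxy]phenyl}-3-{7-[4-(1,3-dioxolan-2-yl)phenoxy]-2,2-diphenyl-1,3-benzodioxol-5-yl}-3-hydroxypropanoic acid F3 as a diastereomer mixture. Oxidation of F3 with Dess–Martin periodinane (CH2Cl2, rt) gives beta-keto acid 14, and warming in toluene gives 15.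

Step 15 (macrocyclic Wittig may give oligomers). The fallback sets out from 18 and comes back at 23, then 24. Alcohol 18 is oxidised with MnO2 (CH2Cl2, rt) to (1S)-2-{3-[2-(benzyloxy)-6-formylphenoxy]phenyl}-1-{7-[4-(1,3-dioxolan-2-yl)phenoxy]-2,2-diphenyl-1,3-benzodioxol-5-yl}ethyl acetate F4. The acetal is hydrolysed with 1 M aq. HBr/THF to (1S)-2-{3-[2-(benzyloxy)-6-formylphenoxy]phenyl}-1-[7-(4-formylphenoxy)-2,2-diphenyl-1,3-benzodioxol-5-yl]ethyl acetate F5. The dialdehyde is then closed by an intramolecular McMurry coupling with low-valent titanium (TiCl4, Zn, pyridine, THF, reflux, slow addition, short contact time so that the acetate is spared). This gives macrocyclic stilbene acetate 23, isolated here, and K2CO3/MeOH at rt removes the acetate to give 24.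

Step 16 (over-reduction of the electron-rich benzylic C–OH during the longer ketal hydrogenolysis). The fallback sets out from 24 and comes back at 25. The carbinol of 24 is silylated (TBSCl, imidazole, DMF, 40 °C) to the macrocyclic stilbene TBS ether F6, whose hindered benzylic silyl ether resists hydrogenolysis. Hydrogenation (H2, 10% Pd/C, THF/EtOAc, rt) gives the saturated, debenzylated and deketalised macrocyclic triphenol TBS ether F7. HF·pyridine in THF/pyridine (0 °C to rt, under argon) then frees the carbinol to give 25.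

**Further compounds**
F1 | step 8 | {7-[4-(1,3-dioxolan-2-yl)phenoxy]-2,2-diphenyl-1,3-benzodioxol-5-yl}methanol | OCc1cc(Oc2ccc(cc2)C2OCCO2)c2OC(c3ccccc3)(c3ccccc3)Oc2c1
F2 | step 8 | 7-[4-(1,3-dioxolan-2-yl)phenoxy]-2,2-diphenyl-1,3-benzodioxole-5-carbaldehyde | O=Cc1cc(Oc2ccc(cc2)C2OCCO2)c2OC(c3ccccc3)(c3ccccc3)Oc2c1
F3 | step 8 | 2-{3-[2-(benzyloxy)-6-({[tert-butyl(dimethyl)silyl]oxy}methyl)phenoxy]phenyl}-3-{7-[4-(1,3-dioxolan-2-yl)phenoxy]-2,2-diphenyl-1,3-benzodioxol-5-yl}-3-hydroxypropanoic acid (diastereomer mixture) | CC(C)(C)[Si](C)(C)OCc1cccc(OCc2ccccc2)c1Oc1cccc(c1)C(C(O)=O)C(O)c1cc(Oc2ccc(cc2)C2OCCO2)c2OC(c3ccccc3)(c3ccccc3)Oc2c1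
F4 | step 15 | (1S)-2-{3-[2-(benzyloxy)-6-formylphenoxy]phenyl}-1-{7-[4-(1,3-dioxolan-2-yl)phenoxy]-2,2-diphenyl-1,3-benzodioxol-5-yl}ethyl acetate | O=Cc1cccc(OCc2ccccc2)c1Oc1cccc(c1)C[C@H](OC(C)=O)c1cc(Oc2ccc(cc2)C2OCCO2)c2OC(c3ccccc3)(c3ccccc3)Oc2c1
F5 | step 15 | (1S)-2-{3-[2-(benzyloxy)-6-formylphenoxy]phenyl}-1-[7-(4-formylphenoxy)-2,2-diphenyl-1,3-benzodioxol-5-yl]ethyl acetate | O=Cc1cccc(OCc2ccccc2)c1Oc1cccc(c1)C[C@H](OC(C)=O)c1cc(Oc2ccc(C=O)cc2)c2OC(c3ccccc3)(c3ccccc3)Oc2c1
F6 | step 16 | TBS ether of macrocyclic stilbene alcohol 24 (E/Z mixture, S) | C1=Cc2cccc(OCc3ccccc3)c2Oc2cccc(c2)C[C@H](O[Si](C)(C)C(C)(C)C)c2cc(Oc3ccc1cc3)c3OC(c4ccccc4)(c4ccccc4)Oc3c2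
F7 | step 16 | TBS ether of the target at the S carbinol oxygen (saturated bridge, three free phenols) | C1Cc2cccc(O)c2Oc2cccc(c2)C[C@H](O[Si](C)(C)C(C)(C)C)c2cc(Oc3ccc1cc3)c(O)c(O)c2
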